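## The problem

CNP0546498.1 is a cyclohexanone (C1) with three substituents on the same face of the ring: an (E)-prop-1-enyl group at C2, a 3-methyltetronic acid joined through its fully substituted C5' at C4, and an (E)-hex-4-enoyl ketone at C5. The configuration is (2S,4S,5R,5'R). Three of the four stereocentres (C5, C4, C5') are contiguous, and C5' is a tertiary carbinol carbon that no later equilibration can correct, so C4 and C5' must be set together and in absolute terms. The remaining centres differ in what controls them. C2 is α to the ring ketone, and its equatorial orientation cis to the C4 substituent is the thermodynamic one. The cis C4/C5 arrangement forces the C5 acyl group axial, so C5 has to be fixed kinetically and kept away from enolising conditions once the side-chain ketone exists. Several groups are fragile: the β,γ-unsaturated ring ketone can move into conjugation or epimerise, the side-chain alkene has allylic C–H bonds that exclude any allylic oxidation after its introduction, the tetronic acid is acidic and nucleophilic at C3', and a cyclohex-2-enone with C4–H in the γ-position and the C5' oxygen in the δ-position can lose that oxygen by vinylogous β-elimination under base. The feature that is exploited is the four-carbon chain made of the hexenoyl carbonyl carbon, C5, C4 and C5'. Closed into a ring it is a cyclobutanone cis-fused to the six-membered ring, the tetronate ring oxygen is the oxygen that a Baeyer–Villiger reaction inserts between the carbonyl carbon and C5', and C3, C2 and C1 are the remaining alkene carbons and the allylic methylene of cyclohexa-1,3-diene.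

## Retrosynthesis

**Side-chain ketone.** Target 29 is traced to its dioxolane 28, and 28 is cut at the bond between the acyl carbon and the pentenyl CH2, giving Weinreb amide 24 and Grignard reagent 27 (from bromide 26, from alcohol 25). This bond is made last among the C–C bonds because the pentenyl alkene would not survive the allylic oxidation of the ring, and because a side-chain ketone present during tetronate closure would enolise and compete with the Dieckmann reaction. The ring ketone therefore already exists when the Grignard reagent is used, which is why it is carried as ketal 18 onwards. The forward step asks only for mono-addition to the amide while the tetronic acid is protected as its magnesium salt.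

**Tetronic acid.** In 24 the C3'–C4' bond is cut (Dieckmann), leading to propanoate methyl ester 23. The C4' ester is traced through acid 22 and alcohol 21 to silyl ether 20, and the propanoate of 20 to tertiary alcohol 19. The alternative cut at O1'–C2' (lactonisation of a γ-hydroxy β-keto ester) is kept as a fallback; the Dieckmann route is chosen because each of its steps is routine on this substrate class. Hydroxy amide 19 is the aminolysis product of lactone 18, so the lactone is a single protecting group for both the tertiary oxygen and the acyl carbon.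

**Ring substituents.** Ketal 18 comes from ketone 17, and 17 from dienone 15 by 1,4-reduction. The C2–propenyl bond of 15 is cut (Suzuki coupling) to iodoenone 13 and boronic acid 14; 13 comes from enone 12, and 12 from cyclohexene 11 by allylic oxidation. Doing all of this on the intact lactone has three advantages: C5 cannot epimerise while it is part of a cis-fused γ-lactone, the lactone shields one face so that protonation at C2 gives the all-cis isomer, and no carbanion chemistry is needed while the enone is present.

**Lactone.** The O–C5' bond of 11 is cut by a retro-Baeyer–Villiger step to cyclobutanone 10. The forward reaction must migrate the fully substituted carbon (normal migratory preference) with retention, and must not epoxidise the ring alkene; the strained cyclobutanone reacts with H2O2 under conditions that alkenes tolerate.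

**Four-membered ring.** Cyclobutanone 10 is cut at the carbonyl–C5 and C4–C5' bonds into cyclohexa-1,3-diene 7 and the keteniminium ion 8 derived from amide 6. Three stereocentres and two skeletal bonds arise from an achiral diene and a simple amide. The forward reaction must control the face of the diene and the orientation of methyl versus silyloxymethyl at C5'.

**Amide.** Amide 6 is cut at the C–N bond to acid 3 and trans-2,5-dimethylpyrrolidine 4; 3 comes from commercial hydroxy ester 1 via silyl ether 2.

## Roads not taken

**Alternative 1:** The C4–C5 bond of the cyclohexane is cut. Epoxy nitrile A2, an open chain that carries the ring ketone as a ketal, the C2 propenyl centre and a trisubstituted epoxide from a Sharpless asymmetric epoxidation, would be deprotonated α to the nitrile with KN(SiMe3)2. The carbanion opens the epoxide at its secondary carbon with inversion (6-exo) to give hydroxy nitrile A1.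
- Merits: the absolute configuration of C4 and C5' rests on a very reliable catalytic epoxidation; the nitrile is converted to the hexenoyl ketone by one Grignard addition; the tertiary alcohol is free, so the tetronate can be built without a lactone-opening step. In these respects it is better than the chosen plan.
- Weak points: the C5 configuration is only kinetically controlled in a ring closure whose product is epimerisable under the same base, and the trans isomer is the stable one. The C2 centre must also be built separately in an acyclic precursor, remote from the epoxide, and the linear sequence to A2 is long.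
- Comparison: the chosen plan enforces cis C4/C5 by ring fusion and reaches the bicyclic core in four steps, at the price of an untested diastereoselection at C5'.

**Alternative 2:** The C5–carbonyl bond is cut. Se-phenyl selenocarbonate A4, made from a tertiary alcohol on a 4,6-disubstituted cyclohex-2-enone, would give an alkoxycarbonyl radical with (Me3Si)3SiH/Et3B/air. The radical adds 5-exo to the enone β-carbon and closes the cis-fused lactone A3.
- Merits: A3 is the tert-butyldimethylsilyl analogue of compound 17, so the ring ketone and the propenyl group are already in place and the four ring-functionalisation steps of the chosen route would be saved. The cis fusion is guaranteed and the conditions are neutral. In late-stage economy it is better.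
- Weak points: the stereochemical problem is moved rather than solved, since A4 needs C2, C4 and the carbinol C5' set beforehand, including the awkward relation between a ring centre and an adjacent acyclic quaternary carbinol. A tertiary alkoxycarbonyl radical can also lose CO2 in competition with cyclisation, and the selenocarbonate of a hindered tertiary alcohol is not trivial to make.
- Comparison: the chosen plan creates C4, C5 and C5' in one step from achiral 7.

**Alternative 3:** The ring is traced to a cyclopentenone. Bromomethyl β-keto ester A6 would undergo a Dowd–Beckwith expansion with Bu3SnH/AIBN to cyclohexenone ester A5, with hydrogen transfer setting C5.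
- Merits: C5' comes from lactic acid through a dioxolanone, which is a dependable source of the quaternary centre, and the dioxolanone can be converted to a tetronic acid with a propanoate enolate in one step, which is shorter than the tetronate sequence of the chosen plan.
- Weak points: the C4/C5' relationship has to be made in an intermolecular bond formation of uncertain diastereoselectivity; C5 depends on the face of a hydrogen-atom transfer to an ester-stabilised radical; enone A5 has the γ-H/δ-acyloxy arrangement prone to elimination; the propenyl group must still be added by the same iodination/coupling/reduction sequence; and tin reagents are required.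
- Comparison: the chosen plan is weaker in tetronate economy but sets the three contiguous centres together.

Key step: step 4

Assumption: the auxiliary enantiomer used is the one that gives the (1S,6R,8R)-cyclobutanone; the sense of induction depends only on the amine enantiomer (the α-centre of 6 is erased in 8).

## Route

Step 1
Reactants: 1 methyl (S)-3-hydroxy-2-methylpropanoate
Product: 2 methyl (S)-2-methyl-3-[tri(propan-2-yl)silyloxy]propanoate
Conditions: iPr3SiCl, imidazole, DMF, rt
Reagents that add atoms: chlorotri(propan-2-yl)silane, CC(C)[Si](Cl)(C(C)C)C(C)C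
Why: Silylation of a primary alcohol; the bulky silyl ether is chosen because it has to survive Tf2O, peroxide, palladium, copper hydride and organomagnesium conditions up to step 13.

Step 2
Reactants: 2 methyl (S)-2-methyl-3-[tri(propan-2-yl)silyloxy]propanoate
Product: 3 (S)-2-methyl-3-[tri(propan-2-yl)silyloxy]propanoic acid
Conditions: LiOH·H2O, THF/MeOH/H2O, rt; then 1 M HCl to pH 3
Reagents that add atoms: lithium hydroxide, [Li+].[OH-]
Why: Ester saponification; any α-epimerisation is without consequence because this centre becomes sp2 in step 4.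

Step 3
Reactants: 3 (S)-2-methyl-3-[tri(propan-2-yl)silyloxy]propanoic acid; 4 trans-2,5-dimethylpyrrolidine (the antipode that gives (1S,6R,8R)-10 in step 4)
Product: 6 (S)-1-(trans-2,5-dimethylpyrrolidin-1-yl)-2-methyl-3-[tri(propan-2-yl)silyloxy]propan-1-one, via acid chloride 5 (not isolated)
Conditions: (COCl)2, cat. DMF, CH2Cl2, 0 °C to rt; then 4, Et3N, CH2Cl2, 0 °C to rt
Reagents that add atoms: none
Why: Amide formation through the acid chloride, the reliable way to acylate an α,α'-disubstituted secondary amine; the enantiopure acid keeps 6 a single diastereomer.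

Step 4
Reactants: 6 (S)-1-(trans-2,5-dimethylpyrrolidin-1-yl)-2-methyl-3-[tri(propan-2-yl)silyloxy]propan-1-one; 7 cyclohexa-1,3-diene
Product: 10 (1S,6R,8R)-8-methyl-8-{[tri(propan-2-yl)silyloxy]methyl}bicyclo[4.2.0]oct-2-en-7-one, via keteniminium triflate 8 (not isolated), via cyclobutaniminium triflate 9 (not isolated)
Conditions: Tf2O (1.2 equiv), 2,4,6-collidine (1.3 equiv), 7 (4 equiv), CH2Cl2, −78 °C to rt; then aq. NaHCO3, 40 °C
Reagents that add atoms: water, O
Why: Tf2O converts amide 6 into its O-triflyl iminium salt and collidine removes the α-proton to give keteniminium triflate 8, in which the α-centre of 6 is erased and the C2-symmetric pyrrolidine ensures a single reactive species. The electrophilic central carbon of 8 bonds to a terminus of diene 7, the position that leaves an allyl cation, and the enamine carbon then captures the adjacent end of that cation; this stepwise, formally [2+2] closure (ionic 4-exo closure onto the allyl cation) gives cyclobutaniminium salt 9, which aqueous NaHCO3 hydrolyses to 10 with release of the auxiliary. The closest known reaction type is the keteniminium–alkene [2+2] cycloaddition of amide-derived salts carrying C2-symmetric pyrrolidines, together with the ketene–diene cycloaddition. C1 and C6 are set together because a four-membered ring can only be cis-fused to the cyclohexene. C8 is set in the same event: the diene should approach the central carbon past the small methyl group, and the ring-closing rotation then turns the bulkier silyloxymethyl group to the concave face, as unsymmetrical ketenes do with cyclic dienes. The absolute sense is controlled by the trans-dimethylpyrrolidine, whose methyl groups differentiate the enantiotopic faces of the reacting double bond in the first bond formation. The step needs [2+2] over [4+2] periselectivity (normal for keteniminium salts), regioselectivity (secured by allyl-cation formation), face selectivity (auxiliary) and endo/exo selectivity at C8 (size difference between methyl and silyloxymethyl); excess diene and low temperature are used against cationic oligomerisation of 7.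

Step 5
Reactants: 10 (1S,6R,8R)-8-methyl-8-{[tri(propan-2-yl)silyloxy]methyl}bicyclo[4.2.0]oct-2-en-7-one
Product: 11 (3R,3aS,7aR)-3-methyl-3-{[tri(propan-2-yl)silyloxy]methyl}-3a,6,7,7a-tetrahydro-2-benzofuran-1(3H)-one
Conditions: 30% aq. H2O2, AcOH, 0 °C to rt
Reagents that add atoms: hydrogen peroxide, OO
Why: Baeyer–Villiger oxidation; the strained cyclobutanone reacts with H2O2 under conditions that do not epoxidise the ring alkene, and the fully substituted C8 migrates with retention, so oxygen enters between the carbonyl carbon and the quaternary carbon and the configuration of the future C5' is kept.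

Step 6
Reactants: 11 (3R,3aS,7aR)-3-methyl-3-{[tri(propan-2-yl)silyloxy]methyl}-3a,6,7,7a-tetrahydro-2-benzofuran-1(3H)-one
Product: 12 (3R,3aS,7aR)-3-methyl-3-{[tri(propan-2-yl)silyloxy]methyl}-3a,7a-dihydro-2-benzofuran-1,6(3H,7H)-dione
Conditions: Rh2(cap)4 (cap = caprolactamate; 1 mol%), 70% aq. tBuOOH, ClCH2CH2Cl, 40 °C
Reagents that add atoms: tert-butyl hydroperoxide, CC(C)(C)OO
Why: Radical allylic C–H oxidation by tert-butylperoxyl radicals; the only allylic methylene (C6) should be attacked, and the allyl radical should be trapped at its unhindered end, remote from the neopentyl-like C3a, so the alkene stays at C4=C5. Base-free conditions avoid vinylogous β-elimination of the lactone oxygen from the enone.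

Step 7
Reactants: 12 (3R,3aS,7aR)-3-methyl-3-{[tri(propan-2-yl)silyloxy]methyl}-3a,7a-dihydro-2-benzofuran-1,6(3H,7H)-dione
Product: 13 (3R,3aR,7aR)-5-iodo-3-methyl-3-{[tri(propan-2-yl)silyloxy]methyl}-3a,7a-dihydro-2-benzofuran-1,6(3H,7H)-dione
Conditions: I2, pyridine, CH2Cl2, 0 °C to rt
Reagents that add atoms: iodine, II
Why: α-Iodination of a cyclohexenone by reversible pyridine conjugate addition, iodination of the enolate and elimination; the 3a-descriptor changes only because iodine alters the priorities.

Step 8
Reactants: 13 (3R,3aR,7aR)-5-iodo-3-methyl-3-{[tri(propan-2-yl)silyloxy]methyl}-3a,7a-dihydro-2-benzofuran-1,6(3H,7H)-dione; 14 (E)-prop-1-enylboronic acid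
Product: 15 (3R,3aS,7aR)-3-methyl-5-[(E)-prop-1-enyl]-3-{[tri(propan-2-yl)silyloxy]methyl}-3a,7a-dihydro-2-benzofuran-1,6(3H,7H)-dione
Conditions: Pd(PhCN)2Cl2 (5 mol%), Ph3As (10 mol%), Ag2O, THF/H2O 8:1, rt
Reagents that add atoms: none
Why: Suzuki–Miyaura coupling of an α-iodoenone (oxidative addition of the C–I bond to zerovalent palladium, Ag2O-assisted transmetalation) with retention of the E geometry; the mild room-temperature base leaves the lactone and the γ-proton untouched.

Step 9
Reactants: 15 (3R,3aS,7aR)-3-methyl-5-[(E)-prop-1-enyl]-3-{[tri(propan-2-yl)silyloxy]methyl}-3a,7a-dihydro-2-benzofuran-1,6(3H,7H)-dione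
Product: 17 (3R,3aS,5S,7aR)-3-methyl-5-[(E)-prop-1-enyl]-3-{[tri(propan-2-yl)silyloxy]methyl}hexahydro-2-benzofuran-1,6-dione, via silyl dienol ether 16 (not isolated)
Conditions: [(Ph3P)CuH]6 (5 mol%), PhMe2SiH (1.5 equiv), toluene, rt; then 1 M HCl, THF, 0 °C
Reagents that add atoms: none
Why: Copper hydride-catalysed 1,4-hydrosilylation of the enone delivers hydride to the unsubstituted β-carbon and leaves the isolated propenyl alkene and the lactone alone. Hydrolysis of dienol ether 16 protonates the α-carbon (the kinetic site) from the convex face opposite the lactone ring, which places the propenyl group cis to the C3a substituent (5S); this is also the equatorial, thermodynamically preferred epimer.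

Step 10
Reactants: 17 (3R,3aS,5S,7aR)-3-methyl-5-[(E)-prop-1-enyl]-3-{[tri(propan-2-yl)silyloxy]methyl}hexahydro-2-benzofuran-1,6-dione
Product: 18 (3R,3aS,5S,7aR)-6,6-(ethylenedioxy)-3-methyl-5-[(E)-prop-1-enyl]-3-{[tri(propan-2-yl)silyloxy]methyl}hexahydro-2-benzofuran-1(3H)-one
Conditions: Me3SiOCH2CH2OSiMe3, Me3SiOTf (5 mol%), CH2Cl2, −78 to −20 °C; pyridine quench
Reagents that add atoms: 1,2-bis(trimethylsilyloxy)ethane, C[Si](C)(C)OCCO[Si](C)(C)C
Why: Aprotic low-temperature ketalisation, which does not move the β,γ-double bond; the dioxolane masks the ring ketone against the amide base, the ester enolate and the Grignard reagent of steps 11–18.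

Step 11
Reactants: 18 (3R,3aS,5S,7aR)-6,6-(ethylenedioxy)-3-methyl-5-[(E)-prop-1-enyl]-3-{[tri(propan-2-yl)silyloxy]methyl}hexahydro-2-benzofuran-1(3H)-one
Product: 19 (6S,8S,9R)-8-[(2R)-2-hydroxy-1-{[tri(propan-2-yl)silyl]oxy}propan-2-yl]-N-methoxy-N-methyl-6-[(E)-prop-1-enyl]-1,4-dioxaspiro[4.5]decane-9-carboxamide
Conditions: MeNHOMe·HCl, iPrMgCl, THF, −20 to 0 °C
Reagents that add atoms: N,O-dimethylhydroxylamine hydrochloride, CNOC.Cl
Why: Aminolysis of the γ-lactone by the chloromagnesium amide gives the Weinreb amide and frees the tertiary alcohol; the amide α-proton is not acidic enough to endanger the C9 (future C5) configuration, and the crude hydroxy amide is carried on at once to avoid acid-induced relactonisation.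

Step 12
Reactants: 19 (6S,8S,9R)-8-[(2R)-2-hydroxy-1-{[tri(propan-2-yl)silyl]oxy}propan-2-yl]-N-methoxy-N-methyl-6-[(E)-prop-1-enyl]-1,4-dioxaspiro[4.5]decane-9-carboxamide
Product: 20 (2R)-2-[(6S,8S,9R)-9-[methoxy(methyl)carbamoyl]-6-[(E)-prop-1-enyl]-1,4-dioxaspiro[4.5]decan-8-yl]-1-{[tri(propan-2-yl)silyl]oxy}propan-2-yl propanoate
Conditions: (EtCO)2O (excess), DMAP, Et3N, CH2Cl2, rt to 40 °C
Reagents that add atoms: propanoic anhydride, CCC(=O)OC(=O)CC
Why: DMAP-catalysed acylation of a tertiary alcohol through the acylpyridinium ion; the basic, non-Lewis-acidic medium is chosen so that neither the ketal nor the γ-hydroxy amide (relactonisation) is activated.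

Step 13
Reactants: 20 (2R)-2-[(6S,8S,9R)-9-[methoxy(methyl)carbamoyl]-6-[(E)-prop-1-enyl]-1,4-dioxaspiro[4.5]decan-8-yl]-1-{[tri(propan-2-yl)silyl]oxy}propan-2-yl propanoate
Product: 21 (2R)-1-hydroxy-2-[(6S,8S,9R)-9-[methoxy(methyl)carbamoyl]-6-[(E)-prop-1-enyl]-1,4-dioxaspiro[4.5]decan-8-yl]propan-2-yl propanoate
Conditions: HF·pyridine, pyridine, THF, 0 °C to rt
Reagents that add atoms: none
Why: Fluoride cleavage of the primary silyl ether; the buffered, weakly acidic reagent is preferred to basic fluoride so that the propanoate does not migrate from the tertiary to the new primary oxygen, and the dioxolane tolerates it.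

Step 14
Reactants: 21 (2R)-1-hydroxy-2-[(6S,8S,9R)-9-[methoxy(methyl)carbamoyl]-6-[(E)-prop-1-enyl]-1,4-dioxaspiro[4.5]decan-8-yl]propan-2-yl propanoate
Product: 22 (2R)-2-[(6S,8S,9R)-9-[methoxy(methyl)carbamoyl]-6-[(E)-prop-1-enyl]-1,4-dioxaspiro[4.5]decan-8-yl]-2-(propanoyloxy)propanoic acid
Conditions: TEMPO (cat.), PhI(OAc)2, MeCN/pH 7 phosphate buffer, rt
Reagents that add atoms: water, O
Why: Oxoammonium-mediated oxidation of the primary alcohol to the acid through the aldehyde hydrate; it is neutral, does not touch the alkene, and removes the free hydroxyl promptly.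

Step 15
Reactants: 22 (2R)-2-[(6S,8S,9R)-9-[methoxy(methyl)carbamoyl]-6-[(E)-prop-1-enyl]-1,4-dioxaspiro[4.5]decan-8-yl]-2-(propanoyloxy)propanoic acid
Product: 23 methyl (2R)-2-[(6S,8S,9R)-9-[methoxy(methyl)carbamoyl]-6-[(E)-prop-1-enyl]-1,4-dioxaspiro[4.5]decan-8-yl]-2-(propanoyloxy)propanoate
Conditions: Me3SiCHN2, toluene/MeOH, 0 °C
Reagents that add atoms: (trimethylsilyl)diazomethane, C[Si](C)(C)C=[N+]=[N-]
Why: Methyl ester formation by O-alkylation of the carboxylic acid under neutral conditions that leave the tertiary propanoate in place.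

Step 16
Reactants: 23 methyl (2R)-2-[(6S,8S,9R)-9-[methoxy(methyl)carbamoyl]-6-[(E)-prop-1-enyl]-1,4-dioxaspiro[4.5]decan-8-yl]-2-(propanoyloxy)propanoate
Product: 24 (6S,8S,9R)-8-[(2R)-3-hydroxy-2,4-dimethyl-5-oxo-2,5-dihydrofuran-2-yl]-N-methoxy-N-methyl-6-[(E)-prop-1-enyl]-1,4-dioxaspiro[4.5]decane-9-carboxamide
Conditions: LiN(SiMe3)2 (2.5 equiv), THF, −78 to 0 °C; then cold 0.5 M HCl to pH 3
Reagents that add atoms: none
Why: Dieckmann condensation: the propanoate enolate attacks the neighbouring methyl ester (5-exo-trig) and the product is held as the stable tetronate anion. The quaternary carbon has no α-proton, and the only ketone-type carbonyl is masked, so no other enolate competes.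

Step 17
Reactants: 25 (E)-pent-3-en-1-ol
Product: 26 (E)-5-bromopent-2-ene
Conditions: CBr4, PPh3, CH2Cl2, 0 °C
Reagents that add atoms: tetrabromomethane, BrC(Br)(Br)Br
Why: Appel reaction; SN2 displacement at the primary carbon leaves the alkene geometry untouched.

Step 18
Reactants: 24 (6S,8S,9R)-8-[(2R)-3-hydroxy-2,4-dimethyl-5-oxo-2,5-dihydrofuran-2-yl]-N-methoxy-N-methyl-6-[(E)-prop-1-enyl]-1,4-dioxaspiro[4.5]decane-9-carboxamide; 26 (E)-5-bromopent-2-ene
Product: 28 (E)-1-[(6S,8S,9R)-8-[(2R)-3-hydroxy-2,4-dimethyl-5-oxo-2,5-dihydrofuran-2-yl]-6-[(E)-prop-1-enyl]-1,4-dioxaspiro[4.5]decan-9-yl]hex-4-en-1-one, via Grignard reagent 27 (not isolated)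
Conditions: 26, Mg, THF, rt; then 24, THF, −20 to 0 °C (4 equiv of 27); aq. NH4Cl
Reagents that add atoms: none
Why: Grignard addition to a Weinreb amide: the first equivalent converts the tetronic acid into its unreactive magnesium salt, and the chelated tetrahedral intermediate prevents over-addition. The ketone appears only on work-up, so C5 is never exposed to base as a ketone.

Step 19
Reactants: 28 (E)-1-[(6S,8S,9R)-8-[(2R)-3-hydroxy-2,4-dimethyl-5-oxo-2,5-dihydrofuran-2-yl]-6-[(E)-prop-1-enyl]-1,4-dioxaspiro[4.5]decan-9-yl]hex-4-en-1-one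
Product: 29 (2S,4S,5R)-5-[(E)-hex-4-enoyl]-4-[(2R)-3-hydroxy-2,4-dimethyl-5-oxo-2,5-dihydrofuran-2-yl]-2-[(E)-prop-1-enyl]cyclohexan-1-one
Conditions: PPTS, acetone/H2O 10:1, rt to 40 °C
Reagents that add atoms: water, O
Why: Acid-catalysed hydrolysis of the dioxolane under weakly acidic aqueous conditions, in which water should trap the oxocarbenium ion faster than it loses the C2 proton; the alkene position and the C2 and C5 configurations are therefore expected to be kept, C2 being the thermodynamic epimer in any case.

## Compound list

1 | methyl (S)-3-hydroxy-2-methylpropanoate | COC(=O)[C@@H](C)CO | starting material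
2 | methyl (S)-2-methyl-3-[tri(propan-2-yl)silyloxy]propanoate | COC(=O)[C@@H](C)CO[Si](C(C)C)(C(C)C)C(C)C | intermediate
3 | (S)-2-methyl-3-[tri(propan-2-yl)silyloxy]propanoic acid | OC(=O)[C@@H](C)CO[Si](C(C)C)(C(C)C)C(C)C | intermediate
4 | trans-2,5-dimethylpyrrolidine (one enantiomer; pyrrolidine stereocentres left unspecified in the SMILES of 4, 6, 8 and 9) | CC1CCC(C)N1 | starting material
5 | (S)-2-methyl-3-[tri(propan-2-yl)silyloxy]propanoyl chloride | ClC(=O)[C@@H](C)CO[Si](C(C)C)(C(C)C)C(C)C | intermediate (not isolated)
6 | (S)-1-(trans-2,5-dimethylpyrrolidin-1-yl)-2-methyl-3-[tri(propan-2-yl)silyloxy]propan-1-one | C[C@@H](CO[Si](C(C)C)(C(C)C)C(C)C)C(=O)N1C(C)CCC1C | intermediate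
7 | cyclohexa-1,3-diene | C1=CC=CCC1 | starting material
8 | trans-2,5-dimethyl-1-{2-methyl-3-[tri(propan-2-yl)silyloxy]prop-1-enylidene}pyrrolidinium triflate (keteniminium salt) | CC(CO[Si](C(C)C)(C(C)C)C(C)C)=C=[N+]1C(C)CCC1C.[O-]S(=O)(=O)C(F)(F)F | intermediate (not isolated)
9 | cyclobutaniminium triflate corresponding to 10 (C7=N+ of the trans-dimethylpyrrolidinium in place of C7=O; ring configuration as in 10) | CC1CCC(C)[N+]1=C1[C@@H]2CCC=C[C@@H]2[C@@]1(CO[Si](C(C)C)(C(C)C)C(C)C)C.[O-]S(=O)(=O)C(F)(F)F | intermediate (not isolated)
10 | (1S,6R,8R)-8-methyl-8-{[tri(propan-2-yl)silyloxy]methyl}bicyclo[4.2.0]oct-2-en-7-one (cis-fused; silyloxymethyl on the concave face) | O=C2[C@@H]1CCC=C[C@@H]1[C@@]2(CO[Si](C(C)C)(C(C)C)C(C)C)C | intermediate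
11 | (3R,3aS,7aR)-3-methyl-3-{[tri(propan-2-yl)silyloxy]methyl}-3a,6,7,7a-tetrahydro-2-benzofuran-1(3H)-one | O=C2[C@@H]1CCC=C[C@@H]1[C@@](O2)(CO[Si](C(C)C)(C(C)C)C(C)C)C | intermediate
12 | (3R,3aS,7aR)-3-methyl-3-{[tri(propan-2-yl)silyloxy]methyl}-3a,7a-dihydro-2-benzofuran-1,6(3H,7H)-dione | O=C2[C@@H]1CC(=O)C=C[C@@H]1[C@@](O2)(CO[Si](C(C)C)(C(C)C)C(C)C)C | intermediate
13 | (3R,3aR,7aR)-5-iodo-3-methyl-3-{[tri(propan-2-yl)silyloxy]methyl}-3a,7a-dihydro-2-benzofuran-1,6(3H,7H)-dione | O=C2[C@@H]1CC(=O)C(I)=C[C@@H]1[C@@](O2)(CO[Si](C(C)C)(C(C)C)C(C)C)C | intermediate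
14 | (E)-prop-1-enylboronic acid | C/C=C/B(O)O | starting material
15 | (3R,3aS,7aR)-3-methyl-5-[(E)-prop-1-enyl]-3-{[tri(propan-2-yl)silyloxy]methyl}-3a,7a-dihydro-2-benzofuran-1,6(3H,7H)-dione | O=C2[C@@H]1CC(=O)C(/C=C/C)=C[C@@H]1[C@@](O2)(CO[Si](C(C)C)(C(C)C)C(C)C)C | intermediate
16 | (3R,3aS,7aR)-6-[dimethyl(phenyl)silyloxy]-3-methyl-5-[(E)-prop-1-enyl]-3-{[tri(propan-2-yl)silyloxy]methyl}-3a,4,7,7a-tetrahydro-2-benzofuran-1(3H)-one | O=C2[C@@H]1CC(O[Si](C)(C)c3ccccc3)=C(/C=C/C)C[C@@H]1[C@@](O2)(CO[Si](C(C)C)(C(C)C)C(C)C)C | intermediate (not isolated)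
17 | (3R,3aS,5S,7aR)-3-methyl-5-[(E)-prop-1-enyl]-3-{[tri(propan-2-yl)silyloxy]methyl}hexahydro-2-benzofuran-1,6-dione | O=C2[C@@H]1CC(=O)[C@H](/C=C/C)C[C@@H]1[C@@](O2)(CO[Si](C(C)C)(C(C)C)C(C)C)C | intermediate
18 | (3R,3aS,5S,7aR)-6,6-(ethylenedioxy)-3-methyl-5-[(E)-prop-1-enyl]-3-{[tri(propan-2-yl)silyloxy]methyl}hexahydro-2-benzofuran-1(3H)-one (1,3-dioxolane ketal of 17) | O=C2[C@@H]1CC3(OCCO3)[C@H](/C=C/C)C[C@@H]1[C@@](O2)(CO[Si](C(C)C)(C(C)C)C(C)C)C | intermediate
19 | (6S,8S,9R)-8-[(2R)-2-hydroxy-1-{[tri(propan-2-yl)silyl]oxy}propan-2-yl]-N-methoxy-N-methyl-6-[(E)-prop-1-enyl]-1,4-dioxaspiro[4.5]decane-9-carboxamide | CON(C)C(=O)[C@@H]1CC2(OCCO2)[C@H](/C=C/C)C[C@@H]1[C@@](O)(CO[Si](C(C)C)(C(C)C)C(C)C)C | intermediate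
20 | (2R)-2-[(6S,8S,9R)-9-[methoxy(methyl)carbamoyl]-6-[(E)-prop-1-enyl]-1,4-dioxaspiro[4.5]decan-8-yl]-1-{[tri(propan-2-yl)silyl]oxy}propan-2-yl propanoate | CON(C)C(=O)[C@@H]1CC2(OCCO2)[C@H](/C=C/C)C[C@@H]1[C@@](OC(=O)CC)(CO[Si](C(C)C)(C(C)C)C(C)C)C | intermediate
21 | (2R)-1-hydroxy-2-[(6S,8S,9R)-9-[methoxy(methyl)carbamoyl]-6-[(E)-prop-1-enyl]-1,4-dioxaspiro[4.5]decan-8-yl]propan-2-yl propanoate | CON(C)C(=O)[C@@H]1CC2(OCCO2)[C@H](/C=C/C)C[C@@H]1[C@@](OC(=O)CC)(CO)C | intermediate
22 | (2R)-2-[(6S,8S,9R)-9-[methoxy(methyl)carbamoyl]-6-[(E)-prop-1-enyl]-1,4-dioxaspiro[4.5]decan-8-yl]-2-(propanoyloxy)propanoic acid | CON(C)C(=O)[C@@H]1CC2(OCCO2)[C@H](/C=C/C)C[C@@H]1[C@@](OC(=O)CC)(C(=O)O)C | intermediate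
23 | methyl (2R)-2-[(6S,8S,9R)-9-[methoxy(methyl)carbamoyl]-6-[(E)-prop-1-enyl]-1,4-dioxaspiro[4.5]decan-8-yl]-2-(propanoyloxy)propanoate | CON(C)C(=O)[C@@H]1CC2(OCCO2)[C@H](/C=C/C)C[C@@H]1[C@@](OC(=O)CC)(C(=O)OC)C | intermediate
24 | (6S,8S,9R)-8-[(2R)-3-hydroxy-2,4-dimethyl-5-oxo-2,5-dihydrofuran-2-yl]-N-methoxy-N-methyl-6-[(E)-prop-1-enyl]-1,4-dioxaspiro[4.5]decane-9-carboxamide | CON(C)C(=O)[C@@H]1CC2(OCCO2)[C@H](/C=C/C)C[C@@H]1[C@@]1(C)OC(=O)C(C)=C1O | intermediate
25 | (E)-pent-3-en-1-ol | C/C=C/CCO | starting material
26 | (E)-5-bromopent-2-ene | C/C=C/CCBr | intermediate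
27 | (E)-pent-3-enylmagnesium bromide | C/C=C/CC[Mg]Br | intermediate (not isolated)
28 | (E)-1-[(6S,8S,9R)-8-[(2R)-3-hydroxy-2,4-dimethyl-5-oxo-2,5-dihydrofuran-2-yl]-6-[(E)-prop-1-enyl]-1,4-dioxaspiro[4.5]decan-9-yl]hex-4-en-1-one | C/C=C/CCC(=O)[C@@H]1CC2(OCCO2)[C@H](/C=C/C)C[C@@H]1[C@@]1(C)OC(=O)C(C)=C1O | intermediate
29 | (2S,4S,5R)-5-[(E)-hex-4-enoyl]-4-[(2R)-3-hydroxy-2,4-dimethyl-5-oxo-2,5-dihydrofuran-2-yl]-2-[(E)-prop-1-enyl]cyclohexan-1-one | C/C=C/CCC(=O)[C@@H]1CC(=O)[C@H](/C=C/C)C[C@@H]1[C@@]1(C)OC(=O)C(C)=C1O | target

## Step count and risks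

Total: 19 steps. Longest linear sequence: 18 steps (steps 1–16, 18 and 19; step 17 is a one-step branch).

**Step 4 (key step).** The most likely failure is poor orientation at C8 during ring closure, with methyl instead of silyloxymethyl turning to the concave face, or weak face selection by the auxiliary; cationic oligomerisation of the diene by the keteniminium salt would lower conversion. This pairing of an α,α-unsymmetrical salt with a cyclic diene has no direct model. The fallback sets out from acid chloride 5 (made from 3 as in step 3) and diene 7. Triethylamine dehydrochlorinates 5 to methyl{[tri(propan-2-yl)silyloxy]methyl}ketene F1, which is trapped in refluxing diene 7 in a thermal ketene–diene [2+2] cycloaddition, a reaction whose preference for the larger ketene substituent on the concave face is well established. The racemic cycloadduct consists of 10 and its enantiomer F2 and would be resolved by preparative chromatography on a chiral stationary phase; the route is rejoined at 10.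

**Step 6.** Hydrogen abstraction or oxygen trapping at the wrong allylic site (the tertiary C3a–H, or the allyl-radical terminus next to C3a, which gives the transposed enone) and over-oxidation are the likely problems, since the radical has two reactive termini. The fallback sets out from 11 and uses SeO2 (cat.)/tBuOOH in CH2Cl2. This is an ene reaction followed by a [2,3]-shift, which returns the double bond to C4=C5 and hydroxylates the methylene carbon, so no transposed product can arise. It gives the allylic alcohol (3R,3aS,7aR)-6-hydroxy-3-methyl-3-{[tri(propan-2-yl)silyloxy]methyl}-3a,6,7,7a-tetrahydro-2-benzofuran-1(3H)-one F3 (either carbinol epimer), which MnO2 in CH2Cl2 oxidises to 12.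

**Step 12.** Acylation of the hindered tertiary alcohol may be slow enough for relactonisation of the γ-hydroxy amide to 18 to compete, and the following desilylation (step 13) opens a window for acyl migration to the primary oxygen. The fallback avoids both by closing the tetronate through its O1'–C2' bond.
- It sets out from 18. HF·pyridine gives the primary alcohol F4 (the 3-hydroxymethyl lactone), and Dess–Martin periodinane gives the aldehyde F5.
- The lithium enolate of ethyl propanoate (LDA, THF, −78 °C) adds to the aldehyde in preference to the lactone to give the β-hydroxy ester F6 (mixture at the two new centres), and Dess–Martin periodinane gives the β-keto ester F7.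
- Aminolysis of the lactone of F7 with excess MeNHOMe·HCl/iPrMgCl then frees the tertiary alcohol, which lactonises onto the β-keto ester with loss of ethanol on work-up with dilute acid or brief K2CO3/MeOH treatment.
- This gives 24, where the route is rejoined.

**Step 19.** During ketal hydrolysis the oxocarbenium ion could lose the C2 proton and the resulting dienol could reprotonate at the far end of the propenyl group, moving the alkene into conjugation; prolonged acid could also epimerise C5 next to the side-chain ketone. The fallback sets out from 24, where no side-chain ketone is present. The ketal is hydrolysed at this stage (PPTS, acetone/H2O) to the keto amide (1R,2S,4S)-2-[(2R)-3-hydroxy-2,4-dimethyl-5-oxo-2,5-dihydrofuran-2-yl]-N-methoxy-N-methyl-5-oxo-4-[(E)-prop-1-enyl]cyclohexane-1-carboxamide F8. LiN(SiMe3)2 (2.1 equiv, THF, −78 °C) then converts the tetronic acid and the ring ketone into their lithium salts, so the ketone is protected in situ as its enolate while Grignard reagent 27 adds to the Weinreb amide. Aqueous NH4Cl work-up returns the ring ketone by kinetic α-protonation and gives 29 directly.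

## Further compounds

F1 | step 4 | methyl{[tri(propan-2-yl)silyloxy]methyl}ketene | CC(CO[Si](C(C)C)(C(C)C)C(C)C)=C=O
F2 | step 4 | (1R,6S,8S)-8-methyl-8-{[tri(propan-2-yl)silyloxy]methyl}bicyclo[4.2.0]oct-2-en-7-one (enantiomer of 10) | O=C2[C@H]1CCC=C[C@H]1[C@]2(CO[Si](C(C)C)(C(C)C)C(C)C)C
F3 | step 6 | (3R,3aS,7aR)-6-hydroxy-3-methyl-3-{[tri(propan-2-yl)silyloxy]methyl}-3a,6,7,7a-tetrahydro-2-benzofuran-1(3H)-one (either epimer at C6) | O=C2[C@@H]1CC(O)C=C[C@@H]1[C@@](O2)(CO[Si](C(C)C)(C(C)C)C(C)C)C
F4 | step 12 | 3-(hydroxymethyl) analogue of ketal lactone 18 (silyl group removed) | O=C2[C@@H]1CC3(OCCO3)[C@H](/C=C/C)C[C@@H]1[C@@](O2)(CO)C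
F5 | step 12 | 3-formyl analogue of ketal lactone 18 | O=C2[C@@H]1CC3(OCCO3)[C@H](/C=C/C)C[C@@H]1[C@@](O2)(C=O)C
F6 | step 12 | ethyl 3-hydroxy-2-methyl-3-(lactone C3)propanoate derived from F5 (mixture at the two new centres) | O=C2[C@@H]1CC3(OCCO3)[C@H](/C=C/C)C[C@@H]1[C@@](O2)(C(O)C(C)C(=O)OCC)C
F7 | step 12 | ethyl 2-methyl-3-oxo-3-(lactone C3)propanoate derived from F6 (α-methyl centre unspecified) | O=C2[C@@H]1CC3(OCCO3)[C@H](/C=C/C)C[C@@H]1[C@@](O2)(C(=O)C(C)C(=O)OCC)C
F8 | step 19 | (1R,2S,4S)-2-[(2R)-3-hydroxy-2,4-dimethyl-5-oxo-2,5-dihydrofuran-2-yl]-N-methoxy-N-methyl-5-oxo-4-[(E)-prop-1-enyl]cyclohexane-1-carboxamide | CON(C)C(=O)[C@@H]1CC(=O)[C@H](/C=C/C)C[C@@H]1[C@@]1(C)OC(=O)C(C)=C1O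
A1 | alternative 1 | cyclised hydroxy nitrile with cis C4 and C5 substituents (ketal, tert-butyldimethylsilyl ether) | N#C[C@@H]1CC3(OCCO3)[C@H](/C=C/C)C[C@@H]1[C@@](CO[Si](C)(C)C(C)(C)C)(C)O
A2 | alternative 1 | open-chain epoxy nitrile precursor of A1 | N#CCCC1(OCCO1)[C@H](/C=C/C)C[C@@H]2O[C@]2(CO[Si](C)(C)C(C)(C)C)C
A3 | alternative 2 | cis-fused keto lactone carrying the propenyl group (tert-butyldimethylsilyl analogue of 17) | O=C2[C@@H]1CC(=O)[C@H](/C=C/C)C[C@@H]1[C@@](CO[Si](C)(C)C(C)(C)C)(C)O2
A4 | alternative 2 | Se-phenyl selenocarbonate of the tertiary alcohol on the 4,6-disubstituted cyclohex-2-enone | O=C1C=C[C@H](C[C@H]1/C=C/C)[C@](C)(CO[Si](C)(C)C(C)(C)C)OC(=O)[Se]c1ccccc1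
A5 | alternative 3 | cis-4,5-disubstituted cyclohex-2-enone ester with the dioxolanone | COC(=O)[C@@H]1CC(=O)C=C[C@@H]1[C@@]3(C)O[C@H](C(C)(C)C)OC3=O
A6 | alternative 3 | bromomethyl cyclopentenone β-keto ester (bromomethyl trans to the dioxolanone) | COC(=O)[C@]1(CBr)C(=O)C=C[C@@H]1[C@@]2(C)O[C@H](C(C)(C)C)OC2=O
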